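**Plan**
Retrosynthetic cuts, in order: C3'-Br and C5'-Br of ring B (phenol ring), then C4-Br and C6-Br of ring A (methoxy ring), and last the diaryl ether bond C1-O.
Enabling feature: on ring A (C1 ether carbon, C2 OMe) the bromines at C4 and C6 lie meta to OMe, where brominating the ether would never place them. They are para and ortho to C1, where nitro groups open C1 to a phenoxide.
Forward: a guaiacol with nitro groups at C4 and C6 is converted into its C1 chloride and joined to monobenzylated catechol by SNAr. Both benzene rings are bought and no ring is built.
Reduction gives the C4,C6-diamine, and a twofold Sandmeyer reaction puts bromine on both positions in one operation.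
Debenzylation frees the ring B hydroxyl (C2'), which directs two more bromines to C5' (para) and C3' (ortho).
The target is achiral and has no stereocentre, so no stereochemistry has to be set or protected.

Key step: step 5

Remark: both starting materials are catalogue chemicals. The nitroguaiacol is preferred to guaiacol itself because one well-directed nitration of an already deactivated ring avoids oxidative side reactions. The polynitroarenes and the diazonium salt are energetic, so the diazonium salt stays cold, in solution, and is never isolated.

**Route**

Step 1
Reactants: 1 4-nitroguaiacol (2-methoxy-4-nitrophenol)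
Product: 2 4,6-dinitroguaiacol (2-methoxy-4,6-dinitrophenol)
Conditions: HNO3 (65%, 1.1 equiv), AcOH, 10 °C → rt
Reagents that add atoms: nitric acid, O[N+](=O)[O-]
Why: Electrophilic aromatic nitration, in which C6 is the only open position both ortho to the hydroxyl group and meta to the nitro group already present, so the two directing effects agree and the deactivated ring resists oxidation.

Step 2
Reactants: 2 4,6-dinitroguaiacol
Product: 4 2-chloro-1-methoxy-3,5-dinitrobenzene, via aryl phosphorodichloridate 3 (not isolated)
Conditions: POCl3 (3 equiv), PhNEt2 (1.2 equiv), 90 °C; then ice water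
Reagents that add atoms: phosphoryl chloride, O=P(Cl)(Cl)Cl
Why: Chlorodehydroxylation of an activated nitrophenol, in which O-phosphorylation makes a dichlorophosphate leaving group that chloride displaces at C1 by addition-elimination (SNAr) with help from the ortho and para nitro groups, as in the conversion of picric acid into picryl chloride.

Step 3
Reactants: 4 2-chloro-1-methoxy-3,5-dinitrobenzene; 5 2-(benzyloxy)phenol
Product: 6 2-[2-(benzyloxy)phenoxy]-1-methoxy-3,5-dinitrobenzene
Conditions: K2CO3 (1.5 equiv), DMF, rt → 50 °C
Reagents that add atoms: none
Why: SNAr through a Meisenheimer complex stabilised by the C4 and C6 nitro groups should let the phenoxide of 5 enter the doubly flanked C1 without a metal, while the benzyl group stops the second catechol oxygen from closing a dibenzodioxin at C6 and the C2 methoxy group, meta to both nitro groups, is not activated.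

Step 4
Reactants: 6 2-[2-(benzyloxy)phenoxy]-1-methoxy-3,5-dinitrobenzene
Product: 7 4-[2-(benzyloxy)phenoxy]-5-methoxybenzene-1,3-diamine
Conditions: Fe powder (10 equiv), NH4Cl, EtOH/H2O, 80 °C; 7 used at once under N2
Reagents that add atoms: none
Why: Béchamp-type metal reduction under near-neutral conditions takes both nitro groups to amines by stepwise electron and proton transfer and, unlike hydrogenation over palladium, leaves the benzyl ether untouched.

Step 5
Reactants: 7 4-[2-(benzyloxy)phenoxy]-5-methoxybenzene-1,3-diamine
Product: 9 2-[2-(benzyloxy)phenoxy]-1,5-dibromo-3-methoxybenzene, via bis(diazonium) ditosylate 8 (not isolated)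
Conditions: p-TsOH·H2O (6 equiv), t-BuONO (3 equiv), MeCN, 0 °C, 7 added over 1 h; then CuBr2 (3 equiv), CuBr (0.2 equiv), 0 °C → rt
Reagents that add atoms: CuBr2, [Cu+2].[Br-].[Br-] (both new bromines of 9); tert-butyl nitrite, CC(C)(C)ON=O, and p-TsOH, Cc1ccc(cc1)S(=O)(=O)O (terminal nitrogens and counter-ions of 8 only)
Why: Each amino group is N-nitrosated by the acid-activated nitrite and loses water to give a diazonium ion, so 7, protonated the moment it enters the flask, passes into bis(diazonium) salt 8 before any copper is present. Monovalent copper then hands one electron to each diazonium group, N2 departs, and the aryl radical takes a bromine atom from CuBr2, which gives back monovalent copper; this is a twofold Sandmeyer bromination under aprotic alkyl nitrite conditions, the reaction type used on tetrazotised arylenediamines and on 2-phenoxyanilines. Substitution is ipso, so C4-Br and C6-Br form exactly where the nitro groups stood, no ring is closed and no stereocentre arises. The first selectivity needed is diazotisation ahead of azo coupling, oxidation or ring bromination at C3 and C5 of the electron-rich meta-diamine, and it is secured by slow addition into excess acid and nitrite and by holding back CuBr2 until both amines are gone. The second is bromine capture by the C6 radical ahead of attack on ring B (Pschorr-type closure to a dibenzofuran) or hydrogen abstraction from the benzylic CH2, and it rests on the excess of CuBr2 and on the strain of a five-membered closure across the ether oxygen. Displacement of the aryloxy group from the doubly charged ring by water or bromide is held back by the OMe and N2+ groups that flank C1, by the low temperature and by the short life of 8.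

Step 6
Reactants: 9 2-[2-(benzyloxy)phenoxy]-1,5-dibromo-3-methoxybenzene
Product: 10 2-(2,4-dibromo-6-methoxyphenoxy)phenol
Conditions: BCl3 (2 equiv), C6HMe5 (3 equiv), CH2Cl2, −78 °C; then H2O
Reagents that add atoms: none
Why: Lewis acid debenzylation, in which BCl3 binds the benzylic ether oxygen and pentamethylbenzene traps the benzyl cation by Friedel-Crafts alkylation, should at −78 °C spare the aryl methyl ether, the diaryl ether and the C-Br bonds that hydrogenolysis would endanger.

Step 7
Reactants: 10 2-(2,4-dibromo-6-methoxyphenoxy)phenol
Product: 12 2,4-dibromo-6-(2,4-dibromo-6-methoxyphenoxy)phenol (target), via para-monobromophenol 11 (not isolated)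
Conditions: Br2 (2.05 equiv), AcOH, rt
Reagents that add atoms: bromine, BrBr
Why: Electrophilic aromatic bromination is directed by the free hydroxyl group first to its para position (C5') and then to its only open ortho position (C3'), while ring A is shielded by two deactivating bromines and by crowding at C3 and C5.

**Compound list**
1 | 4-nitroguaiacol (2-methoxy-4-nitrophenol) | COc1cc([N+](=O)[O-])ccc1O | starting material
2 | 4,6-dinitroguaiacol (2-methoxy-4,6-dinitrophenol) | COc1cc([N+](=O)[O-])cc([N+](=O)[O-])c1O | intermediate
3 | 2-methoxy-4,6-dinitrophenyl phosphorodichloridate | COc1cc([N+](=O)[O-])cc([N+](=O)[O-])c1OP(=O)(Cl)Cl | intermediate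
4 | 2-chloro-1-methoxy-3,5-dinitrobenzene | COc1cc([N+](=O)[O-])cc([N+](=O)[O-])c1Cl | intermediate
5 | 2-(benzyloxy)phenol | Oc1ccccc1OCc1ccccc1 | starting material
6 | 2-[2-(benzyloxy)phenoxy]-1-methoxy-3,5-dinitrobenzene | COc1cc([N+](=O)[O-])cc([N+](=O)[O-])c1Oc1ccccc1OCc1ccccc1 | intermediate
7 | 4-[2-(benzyloxy)phenoxy]-5-methoxybenzene-1,3-diamine | COc1cc(N)cc(N)c1Oc1ccccc1OCc1ccccc1 | intermediate
8 | 4-[2-(benzyloxy)phenoxy]-5-methoxybenzene-1,3-bis(diazonium) bis(4-methylbenzenesulfonate) | COc1cc([N+]#N)cc([N+]#N)c1Oc1ccccc1OCc1ccccc1.Cc1ccc(S(=O)(=O)[O-])cc1.Cc1ccc(S(=O)(=O)[O-])cc1 | intermediate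
9 | 2-[2-(benzyloxy)phenoxy]-1,5-dibromo-3-methoxybenzene | COc1cc(Br)cc(Br)c1Oc1ccccc1OCc1ccccc1 | intermediate
10 | 2-(2,4-dibromo-6-methoxyphenoxy)phenol | COc1cc(Br)cc(Br)c1Oc1ccccc1O | intermediate
11 | 4-bromo-2-(2,4-dibromo-6-methoxyphenoxy)phenol | COc1cc(Br)cc(Br)c1Oc1cc(Br)ccc1O | intermediate
12 | 2,4-dibromo-6-(2,4-dibromo-6-methoxyphenoxy)phenol | COc1cc(Br)cc(Br)c1Oc1cc(Br)cc(Br)c1O | target

Total step count: 7. Longest linear sequence: 7 steps (1 to 12); 5 enters as bought.

**Steps most likely to fail**

Step 5 (twofold Sandmeyer reaction).
- What may go wrong: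
  - The diamine may couple with its own diazonium ions.
  - The very electrophilic doubly charged ring may couple with ring B of a second molecule.
  - It may lose its aryloxy group through attack of water at C1.
  - One position may be reduced instead of brominated.
- Fallback: it sets out from 6 and comes back at 9, and it never lets two amino or two diazonium groups share the ring.
  - A Zinin reduction (NaSH, aqueous MeOH, 60 °C) should stop after one nitro group, by rule the one ortho to the ether oxygen. This gives 2-[2-(benzyloxy)phenoxy]-3-methoxy-5-nitroaniline F1, a nitroaniline too electron-poor to couple with its own diazonium ion.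
  - Diazotisation (t-BuONO, p-TsOH·H2O, MeCN, 0 °C) gives 2-[2-(benzyloxy)phenoxy]-3-methoxy-5-nitrobenzenediazonium tosylate F2. CuBr2 and catalytic CuBr convert it in the same flask into 2-[2-(benzyloxy)phenoxy]-1-bromo-3-methoxy-5-nitrobenzene F3.
  - Fe and NH4Cl reduce the remaining nitro group to 4-[2-(benzyloxy)phenoxy]-3-bromo-5-methoxyaniline F4.
  - A second diazotisation gives 4-[2-(benzyloxy)phenoxy]-3-bromo-5-methoxybenzenediazonium tosylate F5, and CuBr2 then delivers 9.
  - The site of the first reduction is not critical, because both positions end as C-Br.

Step 2 (chlorodehydroxylation).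
- What may go wrong: the phosphate may be displaced incompletely, the phenol may re-form on aqueous work-up, or chloride may remove the methyl group at the temperature needed.
- Fallback: it sets out from 2 and comes back at 4, and it separates activation from displacement.
  - TsCl and Et3N in CH2Cl2 give 2-methoxy-4,6-dinitrophenyl 4-methylbenzenesulfonate F6, which can be purified.
  - LiCl in DMF at 80 °C then displaces the sulfonate at C1 by SNAr to give 4.

Step 7 (final dibromination).
- What may go wrong: a third bromine may be taken up, or uneven bromination may leave mixtures that are hard to separate at the last stage.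
- Fallback: it sets out from 9 and comes back at 11, so each bromine is introduced in a separate monobromination with one activated site open.
  - NBS in MeCN brominates ring B of the benzyl ether once, para to the benzyloxy group, to give 1-(benzyloxy)-4-bromo-2-(2,4-dibromo-6-methoxyphenoxy)benzene F7.
  - BCl3 and pentamethylbenzene, as in step 6, free 11, which is now isolated and purified.
  - One equivalent of NBS with catalytic diisopropylamine in CH2Cl2, an ortho-selective phenol bromination, then leads to 12.

**Further compounds**
F1 | step 5 | 2-[2-(benzyloxy)phenoxy]-3-methoxy-5-nitroaniline | COc1cc([N+](=O)[O-])cc(N)c1Oc1ccccc1OCc1ccccc1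
F2 | step 5 | 2-[2-(benzyloxy)phenoxy]-3-methoxy-5-nitrobenzenediazonium 4-methylbenzenesulfonate | COc1cc([N+](=O)[O-])cc([N+]#N)c1Oc1ccccc1OCc1ccccc1.Cc1ccc(S(=O)(=O)[O-])cc1
F3 | step 5 | 2-[2-(benzyloxy)phenoxy]-1-bromo-3-methoxy-5-nitrobenzene | COc1cc([N+](=O)[O-])cc(Br)c1Oc1ccccc1OCc1ccccc1
F4 | step 5 | 4-[2-(benzyloxy)phenoxy]-3-bromo-5-methoxyaniline | COc1cc(N)cc(Br)c1Oc1ccccc1OCc1ccccc1
F5 | step 5 | 4-[2-(benzyloxy)phenoxy]-3-bromo-5-methoxybenzenediazonium 4-methylbenzenesulfonate | COc1cc([N+]#N)cc(Br)c1Oc1ccccc1OCc1ccccc1.Cc1ccc(S(=O)(=O)[O-])cc1
F6 | step 2 | 2-methoxy-4,6-dinitrophenyl 4-methylbenzenesulfonate | COc1cc([N+](=O)[O-])cc([N+](=O)[O-])c1OS(=O)(=O)c1ccc(C)cc1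
F7 | step 7 | 1-(benzyloxy)-4-bromo-2-(2,4-dibromo-6-methoxyphenoxy)benzene | COc1cc(Br)cc(Br)c1Oc1cc(Br)ccc1OCc1ccccc1
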